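## Analysis of the target

The target is (1S,2R,5R,6S)-6-(3,4-dimethoxyphenyl)-2-(4-hydroxy-3-methoxyphenyl)-3,7-dioxabicyclo[3.3.0]octan-1-ol, a 1-hydroxy furofuran lignan. Two tetrahydrofuran rings, ring A (C1–C2–O3–C4–C5) and ring B (C1–C5–C6–O7–C8), are cis-fused through the C1–C5 bond. There are four contiguous stereocentres: the tertiary hydroxyl on C1 and the hydrogen on C5 mark the convex face, and both aryl groups (guaiacyl on C2, veratryl on C6) lie on that same face, so both are exo. The two halves differ: the free phenol ring sits next to the carbinol bridgehead, the dimethoxyphenyl ring next to the CH bridgehead, so a dimerisation logic cannot place them. Sensitive sites are the two benzylic ether carbons with electron-rich aryl groups (ionisation under protic or Lewis acid, epimerisation, hydrogenolysis), the para-hydroxybenzyl ether (quinone methide formation) and the tertiary alcohol. The difficulty lies in the fully substituted, oxygenated bridgehead C1 flanked by three stereocentres, and in obtaining one enantiomer. The strategy rests on ring A: its C2–O3–C4 unit is the oxygen of an aryl aldehyde (C2) bonded to a methylene (C4), and C2 and C4 sit cis on the neighbouring carbons C1 and C5. That is the imprint of a carbonyl ylide ArCH=O(+)–CH2(−) added across the C1=C5 double bond of a butenolide that already carries oxygen on C1; ring B is then the lactone, wrong only in the oxidation level of C8.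

## Retrosynthetic reasoning

The locants C1–C8, O3 and O7 of the target are used for the corresponding atoms of all intermediates.

**Phenol unmasking (17 from 16).** The last operation only frees the phenol. The allyl ether of 16 is chosen because it must survive fluoride, hydride, sulfonylation and strong base, and must leave under neutral conditions that do not touch the benzylic ethers. An ester on the phenol would be lost in the hydride step and would leave a free phenol to compete in the closure of ring B. A benzyl ether would need hydrogenolysis, which threatens C2–O3 and C6–O7.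

**Ring B (16 from 14, 14 from 13).** Ring B is cut at O7–C8 and not at C6–O7. The C6–O bond then stays intact through the whole route and carries the C6 configuration, and C8 can be a lactone carbonyl, which is what activates the alkene for the key step. Forward, hydride reduction of lactone 13 gives triol 14, and the ring is reclosed by the C6 oxygen displacing a leaving group at the primary C8. A redox-condensation closure was rejected: it leaves the choice of the activated hydroxyl to an equilibrium in which the electron-rich benzylic C6 centre can ionise. Irreversible sulfonylation of the least hindered hydroxyl (mesylate 15) fixes that choice.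

**Ring A (13 from 6 and 11, through ylide 12).** The bonds C1–C2 and C4–C5 are cut together. This removes ring A and three stereocentres in one step and leaves two fragments of similar size, each from one aromatic building block. Butenolide 6 keeps the C1 oxygen as an enol acetate, so the tertiary alcohol needs no later oxidation at a bridgehead. The forward reaction must join C4 to C5 (not to C1), attack the face of 6 opposite the veratryl group, and place the C2 aryl group exo.

**Butenolide (6 from 4, 4 from 3, 3 from 1).** Butenolide 6 is the enol acetate of a 2,3-dioxo lactone, reached by oxidation of α-hydroxy lactone 4 and trapping of enol 5. Lactone 4 comes from lactone 3 by enolate hydroxylation, and 3 from keto acid 1 by asymmetric transfer hydrogenation with lactonisation through 2. This reduction sets the only stereocentre bought from a catalyst. A direct enantioselective aldol lactonisation of a 2-oxo acid with the electron-rich aromatic aldehyde would be shorter, but such aldehydes are poor acceptors in direct aldol chemistry; reduction of an aryl ketone does not have that weakness.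

**Ylide precursor (11 from 10, 10 from 8 and 9, 8 from 7).** Chloro ether 11 is taken from the symmetrical acetal 10 by exchange of one alkoxy group for chloride with an acyl chloride. The one-pot route from aldehyde, alcohol and mineral acid is reliable for aliphatic aldehydes but not for aromatic ones, whose hemiacetals form poorly. Acetal 10 comes from aldehyde 8 and alcohol 9, and 8 from vanillin 7.

## Alternatives that were turned down

**Alternative 1:** The disconnection is C4–C5 and C1–O on a preformed (S)-3-benzylbutenolide A1, in which C1 is already bonded to C2 as a methylene. Forward, a copper-mediated conjugate addition of a vinyl group goes to C5 anti to the veratryl group, and the lactone enolate is oxidised at C1 by an electrophilic oxygen-transfer reagent on the face away from the new vinyl group, giving hydroxy lactone A2.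
- For it: C5 and C1 are both set by trans induction on a five-membered ring, which is more predictable than the exo/endo question of a cycloaddition. On that point it is stronger than the chosen route.
- Against it: no ring is formed. C2 is still a methylene, so ring A must be made later by turning the vinyl group into a hydroxymethyl group and by an oxidative benzylic C–O closure at C2. That closure again leaves the exo/endo question at C2 open. A1 also takes more steps than 6.
- Comparison: the chosen route is shorter and more convergent. It forms ring A, both C–C bonds and three stereocentres in one step and has C2 at the aldehyde oxidation level from the start.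

**Alternative 2:** The disconnection is the β–β bond C1–C5 together with C6–O7 and C2–O3. Forward, one-electron oxidation of ferulic acid A3 in the presence of excess (E)-3,4-dimethoxycinnamyl alcohol A4 should couple the two β-carbons; the carboxylate closes onto C6 and the alcohol onto the quinone methide carbon C2, giving monolactone A5.
- For it: it is the shortest route by far, needs no protecting groups and makes three bonds and both rings in one flask. On step economy it is stronger than the chosen route.
- Against it: only A3 has a phenol and forms a phenoxy radical. A4 is not a radical partner under these conditions, so cross-coupling must compete with homo-coupling of A3 and with β–5 and β–O–4 modes. Closure of the carboxylate onto C6 needs cationic character at C6 that the non-phenolic ring cannot supply as a quinone methide. There is no source of absolute configuration, and A5 has hydrogen at C1, so the tertiary hydroxyl and the reduction of C8 are still owed.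
- Comparison: the chosen route offers controlled assembly of the two different aryl halves, the C1 oxygen from the outset and the absolute configuration from a catalytic reduction.

**Alternative 3:** The disconnection is C1–C5 and C2–O3 in the acyclic epoxy silyl enol ether A6. Forward, single-electron opening of the oxirane by trivalent titanium gives the C5 radical, which closes 5-exo onto C1 of the enol ether (ring B). The benzylic radical at C2 is then oxidised and captured by the C4 titanium alkoxide (ring A), giving bis-silyl ether A7.
- For it: both rings and the fully substituted C1 are made in one operation, and C8 is already at the ether level, so no lactone reduction and no reclosure are needed. On that point it is stronger than the chosen route.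
- Against it: C5, C1 and C2 all arise from planar radical or cationic centres with only C6 to direct them. The nucleophilic alkyl radical must add to the oxygen-bearing, fully substituted carbon of an electron-rich alkene, which is slow, so reduction of the radical by a second titanium centre with β-elimination can compete. A6 needs a regio- and geometry-defined enol ether of an α-alkoxy ketone and an enantiopure epoxide, a long preparation of a labile substrate.
- Comparison: the chosen route uses a concerted suprafacial addition in which the cis fusion is automatic and only one stereochemical variable, exo or endo at C2, is open, and its two fragments are short and stable.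

Key step: step 7

Remark: keto acid 1 is taken as a catalogue compound.

## Route

Step 1
Reactants: 1 4-(3,4-dimethoxyphenyl)-4-oxobutanoic acid
Product: 3 (S)-5-(3,4-dimethoxyphenyl)dihydrofuran-2(3H)-one, via (S)-4-(3,4-dimethoxyphenyl)-4-hydroxybutanoic acid 2 (not isolated)
Conditions: RuCl[(S,S)-TsDPEN](p-cymene) (cat.), HCO2H/Et3N (5:2), 40 °C; then 1 M HCl, EtOAc, rt
Reagents that add atoms: none
Why: Noyori asymmetric transfer hydrogenation of an aryl alkyl ketone; the (S,S)-catalyst should deliver hydride to the Re face, as for acetophenone, and set the (S)-carbinol that becomes C6, and the γ-hydroxy acid lactonises by acyl substitution without touching the C–O bond of the stereocentre.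

Step 2
Reactants: 3 (S)-5-(3,4-dimethoxyphenyl)dihydrofuran-2(3H)-one
Product: 4 (5S)-5-(3,4-dimethoxyphenyl)-3-hydroxydihydrofuran-2(3H)-one (mixture of C3 epimers)
Conditions: NaN(SiMe3)2, THF, −78 °C; then 2-(phenylsulfonyl)-3-phenyloxaziridine, −78 °C; AcOH quench
Reagents that add atoms: 2-(phenylsulfonyl)-3-phenyloxaziridine, O=S(=O)(c1ccccc1)N1OC1c1ccccc1
Why: Davis oxidation of the sodium lactone enolate; the new C3 centre is destroyed in step 3, so its configuration does not matter, and the benzylic γ-hydrogen of the saturated lactone is not acidic enough to be lost.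

Step 3
Reactants: 4 (5S)-5-(3,4-dimethoxyphenyl)-3-hydroxydihydrofuran-2(3H)-one
Product: 6 (S)-3-acetoxy-5-(3,4-dimethoxyphenyl)furan-2(5H)-one, via (S)-5-(3,4-dimethoxyphenyl)-3-hydroxyfuran-2(5H)-one 5 (not isolated)
Conditions: Dess–Martin periodinane, CH2Cl2, 0 °C to rt; filtration; then Ac2O, pyridine, CH2Cl2, 0 °C
Reagents that add atoms: acetic anhydride, CC(=O)OC(C)=O
Why: Dess–Martin oxidation gives the 2,3-dioxo lactone, which should rest as its conjugated enol 5; O-acetylation of this acidic enol under weak base traps it as the enol acetate without deprotonating the γ-carbon that carries the stereocentre.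

Step 4
Reactants: 7 vanillin
Product: 8 4-(allyloxy)-3-methoxybenzaldehyde
Conditions: allyl bromide, K2CO3, DMF, rt
Reagents that add atoms: allyl bromide, C=CCBr
Why: Williamson etherification of the phenoxide; the allyl ether is stable to acid chloride, fluoride, hydride and base and is removable later under neutral palladium catalysis.

Step 5
Reactants: 8 4-(allyloxy)-3-methoxybenzaldehyde; 9 (trimethylsilyl)methanol
Product: 10 4-(allyloxy)-3-methoxybenzaldehyde bis[(trimethylsilyl)methyl] acetal
Conditions: 9 (2.5 equiv), TsOH·H2O (cat.), cyclohexane, reflux, Dean–Stark; Et3N, concentration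
Reagents that add atoms: none
Why: Acid-catalysed acetalisation driven by azeotropic removal of water; the Si–CH2–O unit has no β-cation pathway and should tolerate the acid.

Step 6
Reactants: 10 4-(allyloxy)-3-methoxybenzaldehyde bis[(trimethylsilyl)methyl] acetal
Product: 11 racemic [4-(allyloxy)-3-methoxyphenyl](chloro)methyl (trimethylsilyl)methyl ether
Conditions: AcCl (1.05 equiv), CH2Cl2, 0 °C to rt; volatiles removed in vacuo; used at once
Reagents that add atoms: acetyl chloride, CC(Cl)=O
Why: Acetal–acyl chloride exchange: acylation of one acetal oxygen expels the ester, and chloride captures the aryl-stabilised oxocarbenium ion; the two alkoxy groups are identical, so only one chloro ether can form, and its stereocentre is erased in step 7.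

Step 7
Reactants: 6 (S)-3-acetoxy-5-(3,4-dimethoxyphenyl)furan-2(5H)-one; 11 racemic [4-(allyloxy)-3-methoxyphenyl](chloro)methyl (trimethylsilyl)methyl ether
Product: 13 (1R,2R,5R,6S)-2-[4-(allyloxy)-3-methoxyphenyl]-6-(3,4-dimethoxyphenyl)-8-oxo-3,7-dioxabicyclo[3.3.0]octan-1-yl acetate, via carbonyl ylide 12 (not isolated)
Conditions: CsF (dried, 3 equiv), MeCN, 0 °C to rt, slow addition of 11 (2 equiv) to 6
Reagents that add atoms: none
Why: Chloride leaves from 11 with oxygen assistance and fluoride removes the silyl group from the resulting α-silyl oxocarbenium ion, a silicon-based 1,3-elimination that gives the non-stabilised ylide 12. The closest known reaction type is the fluoride-induced generation of such ylides from α-chloroalkyl (trimethylsilyl)methyl ethers and their 1,3-dipolar addition to acrylates and butenolides. Ring A closes by an intermolecular, concerted (3+2) cycloaddition in which C4–C5 and C1–C2 form suprafacially on both partners. Regiochemistry: the HOMO coefficient of 12 is largest at the unsubstituted CH2 terminus, because the alkoxyaryl group delocalises it and holds positive character at C2, and the LUMO of the enoate is largest at the β-carbon C5, so C4 bonds to C5. C5 is set by approach of the ylide to the face of 6 opposite the veratryl group on C6. C1 is set by the suprafacial addition, which ties it to C5 and gives the cis fusion with the acetoxy group on the convex face. C2 is set by the exo orientation of the E-configured ylide, whose oxygen and aryl group are turned away from the lactone ring, so that the aryl group ends cis to the acetoxy group. The step needs this regio-, facial and exo selectivity and the survival of the enol acetate and of the C6 configuration under fluoride, which the polarised alkene, the butenolide stereocentre, dry CsF and slow addition are meant to secure.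

Step 8
Reactants: 13 (1R,2R,5R,6S)-2-[4-(allyloxy)-3-methoxyphenyl]-6-(3,4-dimethoxyphenyl)-8-oxo-3,7-dioxabicyclo[3.3.0]octan-1-yl acetate
Product: 14 (2R,3S,4R)-2-[4-(allyloxy)-3-methoxyphenyl]-4-[(S)-(3,4-dimethoxyphenyl)(hydroxy)methyl]-3-(hydroxymethyl)tetrahydrofuran-3-ol
Conditions: LiAlH4, THF, 0 °C to rt; aqueous potassium sodium tartrate (KNaC4H4O6) work-up
Reagents that add atoms: none
Why: Hydride reduction opens the lactone at the acyl C8–O7 bond to the primary alcohol and the C6 carbinol and cleaves the tertiary acetate; no bond to a stereocentre is broken, and the aryl allyl ether and the benzylic ethers are inert.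

Step 9
Reactants: 14 (2R,3S,4R)-2-[4-(allyloxy)-3-methoxyphenyl]-4-[(S)-(3,4-dimethoxyphenyl)(hydroxy)methyl]-3-(hydroxymethyl)tetrahydrofuran-3-ol
Product: 16 (1S,2R,5R,6S)-2-[4-(allyloxy)-3-methoxyphenyl]-6-(3,4-dimethoxyphenyl)-3,7-dioxabicyclo[3.3.0]octan-1-ol, via primary mesylate 15 (not isolated)
Conditions: MsCl (1.1 equiv), 2,4,6-collidine, CH2Cl2, 0 °C; solvent exchange; then NaH (3 equiv), THF, 0 °C to rt
Reagents that add atoms: none
Why: Kinetic sulfonylation with a hindered base should select the primary C8 hydroxyl over the benzylic and tertiary ones; the C6 alkoxide then displaces the mesylate in a 5-exo-tet Williamson etherification, and C6 keeps its configuration because its C–O bond is never broken.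

Step 10
Reactants: 16 (1S,2R,5R,6S)-2-[4-(allyloxy)-3-methoxyphenyl]-6-(3,4-dimethoxyphenyl)-3,7-dioxabicyclo[3.3.0]octan-1-ol
Product: 17 (1S,2R,5R,6S)-6-(3,4-dimethoxyphenyl)-2-(4-hydroxy-3-methoxyphenyl)-3,7-dioxabicyclo[3.3.0]octan-1-ol
Conditions: Pd(PPh3)4 (cat.), morpholine, THF, rt
Reagents that add atoms: none
Why: Tsuji–Trost deallylation: zerovalent palladium ionises the aryl allyl ether to a π-allyl complex and the phenoxide, and morpholine takes up the allyl group; the conditions are neutral, so the benzylic ethers, the tertiary alcohol and all stereocentres are untouched.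

## Compound list

1 | 4-(3,4-dimethoxyphenyl)-4-oxobutanoic acid | COc1ccc(C(=O)CCC(=O)O)cc1OC | starting material
2 | (S)-4-(3,4-dimethoxyphenyl)-4-hydroxybutanoic acid | O=C(O)CC[C@H](O)c1ccc(OC)c(OC)c1 | intermediate (not isolated)
3 | (S)-5-(3,4-dimethoxyphenyl)dihydrofuran-2(3H)-one | O=C1O[C@H](c2ccc(OC)c(OC)c2)CC1 | intermediate
4 | (5S)-5-(3,4-dimethoxyphenyl)-3-hydroxydihydrofuran-2(3H)-one, C3 epimers | O=C1O[C@H](c2ccc(OC)c(OC)c2)CC1O | intermediate
5 | (S)-5-(3,4-dimethoxyphenyl)-3-hydroxyfuran-2(5H)-one | O=C1O[C@H](c2ccc(OC)c(OC)c2)C=C1O | intermediate (not isolated)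
6 | (S)-3-acetoxy-5-(3,4-dimethoxyphenyl)furan-2(5H)-one | O=C1O[C@H](c2ccc(OC)c(OC)c2)C=C1OC(C)=O | intermediate
7 | vanillin (4-hydroxy-3-methoxybenzaldehyde) | COc1cc(C=O)ccc1O | starting material
8 | 4-(allyloxy)-3-methoxybenzaldehyde | COc1cc(C=O)ccc1OCC=C | intermediate
9 | (trimethylsilyl)methanol | C[Si](C)(C)CO | starting material
10 | 4-(allyloxy)-3-methoxybenzaldehyde bis[(trimethylsilyl)methyl] acetal | COc1cc(C(OC[Si](C)(C)C)OC[Si](C)(C)C)ccc1OCC=C | intermediate
11 | racemic [4-(allyloxy)-3-methoxyphenyl](chloro)methyl (trimethylsilyl)methyl ether | C[Si](C)(C)COC(Cl)c1ccc(OCC=C)c(OC)c1 | intermediate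
12 | (E)-carbonyl ylide ArCH=O(+)–CH2(−), Ar = 4-(allyloxy)-3-methoxyphenyl | [CH2-]/[O+]=C/c1ccc(OCC=C)c(OC)c1 | intermediate (not isolated)
13 | (1R,2R,5R,6S)-2-[4-(allyloxy)-3-methoxyphenyl]-6-(3,4-dimethoxyphenyl)-8-oxo-3,7-dioxabicyclo[3.3.0]octan-1-yl acetate | COc1cc([C@H]2OC[C@@H]3[C@@H](c4ccc(OC)c(OC)c4)OC(=O)[C@]23OC(C)=O)ccc1OCC=C | intermediate
14 | (2R,3S,4R)-2-[4-(allyloxy)-3-methoxyphenyl]-4-[(S)-(3,4-dimethoxyphenyl)(hydroxy)methyl]-3-(hydroxymethyl)tetrahydrofuran-3-ol | COc1cc([C@H]2OC[C@H]([C@H](O)c3ccc(OC)c(OC)c3)[C@]2(O)CO)ccc1OCC=C | intermediate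
15 | [(2R,3S,4R)-2-[4-(allyloxy)-3-methoxyphenyl]-4-[(S)-(3,4-dimethoxyphenyl)(hydroxy)methyl]-3-hydroxytetrahydrofuran-3-yl]methyl methanesulfonate | COc1cc([C@H]2OC[C@H]([C@H](O)c3ccc(OC)c(OC)c3)[C@]2(O)COS(C)(=O)=O)ccc1OCC=C | intermediate (not isolated)
16 | (1S,2R,5R,6S)-2-[4-(allyloxy)-3-methoxyphenyl]-6-(3,4-dimethoxyphenyl)-3,7-dioxabicyclo[3.3.0]octan-1-ol | COc1cc([C@H]2OC[C@@H]3[C@@H](c4ccc(OC)c(OC)c4)OC[C@]23O)ccc1OCC=C | intermediate
17 | (1S,2R,5R,6S)-6-(3,4-dimethoxyphenyl)-2-(4-hydroxy-3-methoxyphenyl)-3,7-dioxabicyclo[3.3.0]octan-1-ol | COc1cc([C@H]2OC[C@@H]3[C@@H](c4ccc(OC)c(OC)c4)OC[C@]23O)ccc1O | target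

## Step count and least certain steps

Total: 10 steps. Longest linear sequence: 7 steps (steps 1, 2, 3, 7, 8, 9, 10; the branch from vanillin, steps 4, 5, 6, 7, 8, 9, 10, is equally long).

**Step 7 (key step).** Three processes may defeat it. The short-lived ylide 12 may close to the aryl oxirane or dimerise faster than it adds to the trisubstituted, acetoxy-bearing alkene. The exo preference at C2 may be weak, because the aryl group must pass the acetoxy group on C1. Fluoride may cleave the enol acetate or deprotonate the γ-carbon of 6 and erode the C6 configuration. The fallback takes the C1 oxygen out of the cycloaddition and sets out from lactone 3. α-Selenenylation (LiN(iPr)2, PhSeBr, THF, −78 °C) gives (3RS,5S)-5-(3,4-dimethoxyphenyl)-3-(phenylselanyl)dihydrofuran-2(3H)-one F1. Oxidation with H2O2 (CH2Cl2, 0 °C) and syn-elimination of the selenoxide give (S)-5-(3,4-dimethoxyphenyl)furan-2(5H)-one F2, a dipolarophile of the class on which the ylide addition is established. Addition of ylide 12 from 11 under the conditions of step 7 gives (1S,2S,5R,6S)-2-[4-(allyloxy)-3-methoxyphenyl]-6-(3,4-dimethoxyphenyl)-3,7-dioxabicyclo[3.3.0]octan-8-one F3, in which nothing on C1 crowds the exo aryl group. Bridgehead deprotonation (KN(SiMe3)2, THF, −78 °C) and Davis oxidation on the convex face, the only face that keeps the cis fusion, give (1R,2R,5R,6S)-2-[4-(allyloxy)-3-methoxyphenyl]-6-(3,4-dimethoxyphenyl)-1-hydroxy-3,7-dioxabicyclo[3.3.0]octan-8-one F4. LiAlH4 as in step 8 reduces F4 to triol 14, where the route is rejoined.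

**Step 6.** The alkoxy-substituted α-chloro ether ionises easily, so hydrolysis or self-alkylation of the electron-rich ring may consume 11 before it meets fluoride. The fallback carries the phenol as an electron-poor ester and sets out from vanillin 7.
- Acylation (PivCl, Et3N, CH2Cl2) gives 4-formyl-2-methoxyphenyl pivalate F5.
- Acetalisation with 9 as in step 5 gives 4-{bis[(trimethylsilyl)methoxy]methyl}-2-methoxyphenyl pivalate F6.
- AcCl gives the robust racemic chloro[3-methoxy-4-(pivaloyloxy)phenyl]methyl (trimethylsilyl)methyl ether F7.
- Cycloaddition with 6 under the conditions of step 7 gives (1R,2R,5R,6S)-6-(3,4-dimethoxyphenyl)-2-[3-methoxy-4-(pivaloyloxy)phenyl]-8-oxo-3,7-dioxabicyclo[3.3.0]octan-1-yl acetate F8.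
- LiAlH4 opens the lactone and removes both esters to give (2R,3S,4R)-4-[(S)-(3,4-dimethoxyphenyl)(hydroxy)methyl]-2-(4-hydroxy-3-methoxyphenyl)-3-(hydroxymethyl)tetrahydrofuran-3-ol F9.
- Allyl bromide and K2CO3 in acetone alkylate only the phenoxide and give triol 14, where the route is rejoined.

**Step 9.** Sulfonylation may spill over to the benzylic C6 hydroxyl, whose sulfonate would ionise and scramble C6, and displacement at the neopentyl-type C8 may be slow. The fallback replaces steric selection by chelation control and sets out from triol 14. With TsCl, Et3N and Bu2SnO (cat.) in CH2Cl2, a stannylene acetal can form only on the C1/C8 1,2-diol and passes the sulfonyl group to the primary oxygen. This gives [(2R,3S,4R)-2-[4-(allyloxy)-3-methoxyphenyl]-4-[(S)-(3,4-dimethoxyphenyl)(hydroxy)methyl]-3-hydroxytetrahydrofuran-3-yl]methyl 4-methylbenzenesulfonate F10, which is isolated. K2CO3 in MeOH then closes ring B and returns to 16.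

**Step 3.** The periodinane may oxidise the electron-rich enol 5 further, and the base used for acetylation may deprotonate the γ-carbon and erode the configuration. The fallback reaches 5 without an alcohol oxidation and sets out from lactone 3. Condensation with tert-butoxybis(dimethylamino)methane (neat, 80 °C) gives (S,E)-3-[(dimethylamino)methylene]-5-(3,4-dimethoxyphenyl)dihydrofuran-2(3H)-one F11. Singlet oxygen (O2, rose bengal, visible light, CH2Cl2, −20 °C) cleaves the enamine double bond to the 2,3-dione, that is enol 5, which is acetylated as in step 3 to rejoin the route at 6.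

## Further compounds

F1 | step 7 | (3RS,5S)-5-(3,4-dimethoxyphenyl)-3-(phenylselanyl)dihydrofuran-2(3H)-one | O=C1O[C@H](c2ccc(OC)c(OC)c2)CC1[Se]c1ccccc1
F2 | step 7 | (S)-5-(3,4-dimethoxyphenyl)furan-2(5H)-one | O=C1O[C@H](c2ccc(OC)c(OC)c2)C=C1
F3 | step 7 | (1S,2S,5R,6S)-2-[4-(allyloxy)-3-methoxyphenyl]-6-(3,4-dimethoxyphenyl)-3,7-dioxabicyclo[3.3.0]octan-8-one | COc1cc([C@H]2OC[C@@H]3[C@@H](c4ccc(OC)c(OC)c4)OC(=O)[C@H]23)ccc1OCC=C
F4 | step 7 | (1R,2R,5R,6S)-2-[4-(allyloxy)-3-methoxyphenyl]-6-(3,4-dimethoxyphenyl)-1-hydroxy-3,7-dioxabicyclo[3.3.0]octan-8-one | COc1cc([C@H]2OC[C@@H]3[C@@H](c4ccc(OC)c(OC)c4)OC(=O)[C@]23O)ccc1OCC=C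
F5 | step 6 | 4-formyl-2-methoxyphenyl pivalate | COc1cc(C=O)ccc1OC(=O)C(C)(C)C
F6 | step 6 | 4-{bis[(trimethylsilyl)methoxy]methyl}-2-methoxyphenyl pivalate | COc1cc(C(OC[Si](C)(C)C)OC[Si](C)(C)C)ccc1OC(=O)C(C)(C)C
F7 | step 6 | racemic chloro[3-methoxy-4-(pivaloyloxy)phenyl]methyl (trimethylsilyl)methyl ether | C[Si](C)(C)COC(Cl)c1ccc(OC(=O)C(C)(C)C)c(OC)c1
F8 | step 6 | (1R,2R,5R,6S)-6-(3,4-dimethoxyphenyl)-2-[3-methoxy-4-(pivaloyloxy)phenyl]-8-oxo-3,7-dioxabicyclo[3.3.0]octan-1-yl acetate | COc1cc([C@H]2OC[C@@H]3[C@@H](c4ccc(OC)c(OC)c4)OC(=O)[C@]23OC(C)=O)ccc1OC(=O)C(C)(C)C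
F9 | step 6 | (2R,3S,4R)-4-[(S)-(3,4-dimethoxyphenyl)(hydroxy)methyl]-2-(4-hydroxy-3-methoxyphenyl)-3-(hydroxymethyl)tetrahydrofuran-3-ol | COc1cc([C@H]2OC[C@H]([C@H](O)c3ccc(OC)c(OC)c3)[C@]2(O)CO)ccc1O
F10 | step 9 | [(2R,3S,4R)-2-[4-(allyloxy)-3-methoxyphenyl]-4-[(S)-(3,4-dimethoxyphenyl)(hydroxy)methyl]-3-hydroxytetrahydrofuran-3-yl]methyl 4-methylbenzenesulfonate | COc1cc([C@H]2OC[C@H]([C@H](O)c3ccc(OC)c(OC)c3)[C@]2(O)COS(=O)(=O)c5ccc(C)cc5)ccc1OCC=C
F11 | step 3 | (S,E)-3-[(dimethylamino)methylene]-5-(3,4-dimethoxyphenyl)dihydrofuran-2(3H)-one | O=C1O[C@H](c2ccc(OC)c(OC)c2)C/C1=C\N(C)C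
A1 | alternative 1 | (S)-5-(3,4-dimethoxyphenyl)-3-[3-methoxy-4-(triisopropylsilyloxy)benzyl]furan-2(5H)-one | O=C1O[C@H](c2ccc(OC)c(OC)c2)C=C1Cc1ccc(O[Si](C(C)C)(C(C)C)C(C)C)c(OC)c1
A2 | alternative 1 | (3S,4R,5S)-5-(3,4-dimethoxyphenyl)-3-hydroxy-3-[3-methoxy-4-(triisopropylsilyloxy)benzyl]-4-vinyldihydrofuran-2(3H)-one | O=C1O[C@H](c2ccc(OC)c(OC)c2)[C@@H](C=C)[C@@]1(O)Cc1ccc(O[Si](C(C)C)(C(C)C)C(C)C)c(OC)c1
A3 | alternative 2 | ferulic acid, (E)-3-(4-hydroxy-3-methoxyphenyl)prop-2-enoic acid | COc1cc(/C=C/C(=O)O)ccc1O
A4 | alternative 2 | (E)-3-(3,4-dimethoxyphenyl)prop-2-en-1-ol | COc1ccc(/C=C/CO)cc1OC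
A5 | alternative 2 | 6-(3,4-dimethoxyphenyl)-2-(4-hydroxy-3-methoxyphenyl)-3,7-dioxabicyclo[3.3.0]octan-8-one, formed as the racemate, (1S,2S,5R,6S) enantiomer drawn | COc1cc([C@H]2OC[C@@H]3[C@@H](c4ccc(OC)c(OC)c4)OC(=O)[C@H]23)ccc1O
A6 | alternative 3 | (R)-(3,4-dimethoxyphenyl)(oxiran-2-yl)methyl ether of the tert-butyldimethylsilyl enol ether of 1-hydroxy-3-[4-(tert-butyldimethylsilyloxy)-3-methoxyphenyl]propan-2-one, oxirane carbon and enol geometry not fixed | COc1ccc([C@@H](OCC(O[Si](C)(C)C(C)(C)C)=Cc2ccc(O[Si](C)(C)C(C)(C)C)c(OC)c2)C3CO3)cc1OC
A7 | alternative 3 | (1S,2R,5R,6S)-1-(tert-butyldimethylsilyloxy)-2-[4-(tert-butyldimethylsilyloxy)-3-methoxyphenyl]-6-(3,4-dimethoxyphenyl)-3,7-dioxabicyclo[3.3.0]octane | COc1cc([C@H]2OC[C@@H]3[C@@H](c4ccc(OC)c(OC)c4)OC[C@]23O[Si](C)(C)C(C)(C)C)ccc1O[Si](C)(C)C(C)(C)C
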